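## Retrosynthetic overview
1. Target ⇒ acidolysis of a 4-methoxybenzyl (PMB) ester and O5-acetylation ⇒ the 5α-hydroxy 3α-(6-methylheptanoyl) 4β-tigloyl diester.
2. Key C3–O disconnection: 6-methylheptanoic acid plus the allylic carbon of a 3β,4β-fused tigloxonium ion. The C4–O bond of that ion comes from backside attack of a 3β-tiglate on a 4α,5α-epoxide.
3. The 3β-tigloyloxy 4α,5α-epoxide ⇒ PMB shikimate by two Mitsunobu C–O bond formations (O4→C5 ring closure, tiglate→C3).
4. The carbocycle is bought as (−)-shikimic acid. Ring order: oxirane (C4–C5) first, then the transient 1,3-dioxolan-2-ylium (C3–C4). Both are opened again.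
5. Stereo ledger: C5 is inverted once, C4 once and C3 twice (net retention), so (3R,4S,5R) becomes (3R,4R,5S).

Assumption: the SMILES is taken literally as (3R,4R,5S), the all-trans pattern with C4 and C5 inverted relative to natural (−)-shikimic acid, and 6-methylheptanoic acid is bought.

Convention: shikimate numbering is used (C1 bears the carboxyl group). α is the face that carries 3-OH and 4-OH in natural shikimic acid.

## Route

Step 1
Reactants: 1 (−)-shikimic acid; 2 4-methoxybenzyl chloride
Product: 3 4-methoxybenzyl (3R,4S,5R)-3,4,5-trihydroxycyclohex-1-ene-1-carboxylate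
Conditions: KHCO3, DMF, 40 °C
Reagents that add atoms: 4-methoxybenzyl chloride (2), COc1ccc(CCl)cc1
Why: This is a carboxylate O-alkylation (SN2 on the benzylic chloride) in which KHCO3 deprotonates only the acid, so the three hydroxyls stay free and no stereocentre is touched.

Step 2
Reactants: 3 PMB shikimate; 4 tiglic acid
Product: 6 4-methoxybenzyl (1S,5S,6S)-5-[(E)-2-methylbut-2-enoyloxy]-7-oxabicyclo[4.1.0]hept-3-ene-3-carboxylate, via epoxy alcohol 5 (not isolated)
Conditions: PPh3, DIAD, THF, 0 °C → rt; then 4, PPh3, DIAD, 0 °C → rt (one pot)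
Reagents that add atoms: tiglic acid (4), C/C=C(\C)C(=O)O
Why: Two Mitsunobu reactions run in one flask: without external acid the least hindered 5-OH is activated and the trans 4-O closes onto C5 from the α face (Mitsunobu cyclodehydration, known for alkyl shikimates, inverts C5), and the only remaining hydroxyl, the allylic 3α-OH, is then displaced by tiglate with SN2 inversion to 3β (Mitsunobu esterification), the cis epoxide being unable to participate.

Step 3
Reactants: 6 3β-tigloyloxy 4α,5α-epoxide; 7 6-methylheptanoic acid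
Product: 9 4-methoxybenzyl (3R,4R,5S)-5-hydroxy-3-(6-methylheptanoyloxy)-4-[(E)-2-methylbut-2-enoyloxy]cyclohex-1-ene-1-carboxylate, via tigloxonium ion pair 8 (not isolated)
Conditions: 7 (2 equiv), (PhO)2P(O)OH (10 mol %), 4 Å MS, PhMe, 40 °C
Reagents that add atoms: 6-methylheptanoic acid (7), CC(C)CCCCC(=O)O
Why: Proposed new method: anchimerically relayed carboxylysis of an epoxy ester, in which the hydrogen-bonded phosphoric acid/carboxylic acid pair protonates the oxirane while the anti-disposed 3β-tiglate C=O attacks C4 from the β face (5-exo, inversion at C4, the oxirane oxygen stays on C5 as 5α-OH) to give the conjugation-stabilised cis-fused dioxolan-2-ylium 8, whose allylic and least hindered carbon C3 is then attacked anti (α face, second inversion at C3, net retention) by 6-methylheptanoate under dry conditions, leaving the tigloyl group on O4β and regenerating the catalyst; the only other anti-disposed nucleophile, 5α-OH, merely regenerates protonated 6, so acyloxonium scrambling is excluded, C4 is deactivated by two flanking C–O bonds, and 5α-OH can hydrogen-bond the incoming carboxylate on the α face; the closest known reaction types are Winstein neighbouring-group participation, the anti-opening stage of the Prévost reaction, the acid-induced epoxy-ester to acyloxonium rearrangement, halide opening of shikimate 3,4-acetoxonium ions at C3, and phosphoric-acid-catalysed carboxylysis of epoxides.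

Step 4
Reactants: 9 5α-hydroxy diester; 10 acetic anhydride
Product: 11 4-methoxybenzyl (3R,4R,5S)-5-acetoxy-3-(6-methylheptanoyloxy)-4-[(E)-2-methylbut-2-enoyloxy]cyclohex-1-ene-1-carboxylate
Conditions: Ac2O, pyridine, DMAP (cat.), CH2Cl2, 0 °C
Reagents that add atoms: acetic anhydride (10), CC(=O)OC(C)=O
Why: DMAP-catalysed acetylation (nucleophilic acyl-transfer catalysis) of the only free hydroxyl is much faster at 0 °C than trans-vicinal acyl migration, and the C5–O bond is not broken, so the 5α configuration is retained.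

Step 5
Reactants: 11 PMB triester
Product: 12 (3R,4R,5S)-5-acetoxy-3-(6-methylheptanoyloxy)-4-[(E)-2-methylbut-2-enoyloxy]cyclohex-1-ene-1-carboxylic acid (CNP0225437.1)
Conditions: TFA, anisole, CH2Cl2, 0 °C
Reagents that add atoms: none
Why: This is an SN1 acidolysis of the PMB ester with Friedel–Crafts capture of the 4-methoxybenzyl cation by anisole, while the secondary alkyl esters, the enoate-deactivated allylic ester and the tiglate are inert to cold dilute TFA and no free hydroxyl is left for acyl migration.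

## Compound list
1 | (−)-shikimic acid, (3R,4S,5R)-3,4,5-trihydroxycyclohex-1-ene-1-carboxylic acid (3α,4α,5β) | O[C@H]1[C@H](O)CC(C(=O)O)=C[C@H]1O | starting material
2 | 4-methoxybenzyl chloride | COc1ccc(CCl)cc1 | starting material
3 | 4-methoxybenzyl (3R,4S,5R)-3,4,5-trihydroxycyclohex-1-ene-1-carboxylate (PMB shikimate) | O[C@H]1[C@H](O)CC(C(=O)OCc2ccc(OC)cc2)=C[C@H]1O | intermediate
4 | tiglic acid, (E)-2-methylbut-2-enoic acid | C/C=C(\C)C(=O)O | starting material
5 | 4-methoxybenzyl (1S,5R,6R)-5-hydroxy-7-oxabicyclo[4.1.0]hept-3-ene-3-carboxylate (3α-OH cis to the 4α,5α-epoxide) | O1[C@H]2[C@@H]1CC(C(=O)OCc3ccc(OC)cc3)=C[C@H]2O | intermediate (not isolated)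
6 | 4-methoxybenzyl (1S,5S,6S)-5-[(E)-2-methylbut-2-enoyloxy]-7-oxabicyclo[4.1.0]hept-3-ene-3-carboxylate (3β-tiglate trans to the 4α,5α-epoxide) | O1[C@H]2[C@@H]1CC(C(=O)OCc3ccc(OC)cc3)=C[C@@H]2OC(=O)/C(C)=C/C | intermediate
7 | 6-methylheptanoic acid | CC(C)CCCCC(=O)O | starting material
8 | 3β,4β-cis-fused 2-[(E)-but-2-en-2-yl]-1,3-dioxolan-2-ylium cation of the 5α-hydroxy PMB ester, 6-methylheptanoate counter-ion | O1[C@@H]2[C@@H](O)CC(C(=O)OCc3ccc(OC)cc3)=C[C@@H]2[O+]=C1/C(C)=C/C.CC(C)CCCCC(=O)[O-] | intermediate (not isolated)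
9 | 4-methoxybenzyl (3R,4R,5S)-5-hydroxy-3-(6-methylheptanoyloxy)-4-[(E)-2-methylbut-2-enoyloxy]cyclohex-1-ene-1-carboxylate (3α,4β,5α) | C/C=C(\C)C(=O)O[C@@H]1[C@@H](O)CC(C(=O)OCc2ccc(OC)cc2)=C[C@H]1OC(=O)CCCCC(C)C | intermediate
10 | acetic anhydride | CC(=O)OC(C)=O | starting material
11 | 4-methoxybenzyl (3R,4R,5S)-5-acetoxy-3-(6-methylheptanoyloxy)-4-[(E)-2-methylbut-2-enoyloxy]cyclohex-1-ene-1-carboxylate | C/C=C(\C)C(=O)O[C@@H]1[C@@H](OC(C)=O)CC(C(=O)OCc2ccc(OC)cc2)=C[C@H]1OC(=O)CCCCC(C)C | intermediate
12 | (3R,4R,5S)-5-acetoxy-3-(6-methylheptanoyloxy)-4-[(E)-2-methylbut-2-enoyloxy]cyclohex-1-ene-1-carboxylic acid | C/C=C(\C)C(=O)O[C@@H]1[C@@H](OC(C)=O)CC(C(=O)O)=C[C@H]1OC(=O)CCCCC(C)C | target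

## Step count and risks
Total step count: 5. Longest linear sequence: 5 (1 → 3 → 6 → 9 → 11 → 12).

**Step 3 (the proposed new step).**
- Risks:
  - direct intermolecular carboxylysis of the oxirane at C5;
  - 6-endo participation of the tiglate at C5 instead of 5-exo at C4;
  - capture of 8 only at the acyl carbon, which gives cis-hydroxy esters on work-up;
  - early loss of the PMB group.
- The fallback uses known chemistry only. It sets out from 3 and comes back at 11.
- 2,2-Dimethoxypropane with catalytic CSA in acetone protects the cis-diol as 4-methoxybenzyl 3,4-O-isopropylideneshikimate F1.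
- A Mitsunobu reaction with acetic acid (PPh3, DIAD) inverts C5 and gives 4-methoxybenzyl 5-O-acetyl-3,4-O-isopropylidene-5-epi-shikimate F2.
- 80 % aqueous AcOH at 40 °C removes the acetonide to give the 3α,4α-diol 4-methoxybenzyl 5-O-acetyl-5-epi-shikimate F3.
- DCC/DMAP coupling with 7 at −20 °C acylates the less hindered allylic 3-OH to give 4-methoxybenzyl 5-O-acetyl-3-O-(6-methylheptanoyl)-5-epi-shikimate F4.
- A second Mitsunobu reaction with 4 inverts C4 from the open β face and gives 11. Both neighbouring esters are cis to the leaving group and cannot participate.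

**Step 2.**
- Risks: incomplete second Mitsunobu reaction with the weak acid 4, interference by the hydrazide by-product that binds the epoxy alcohol, and a difficult separation.
- The fallback sets out from 5, which is isolated after the first Mitsunobu stage, and comes back at 6.
- MsCl/Et3N in CH2Cl2 at 0 °C gives the allylic mesylate 4-methoxybenzyl (3α)-3-O-mesyl-4α,5α-epoxide F5.
- Cesium tiglate (from 4 and Cs2CO3) in DMF at rt displaces the mesylate by SN2 at the activated allylic carbon with inversion and delivers 6.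

**Step 4.**
- Risks: pyridine/DMAP may trigger O4→O5 tigloyl migration, or vinylogous deprotonation at H-3, before acetylation is complete.
- The fallback sets out from 9 and comes back at 12. It swaps the order of the last two operations so that no base is ever used.
- TFA/anisole in CH2Cl2 at 0 °C first gives the hydroxy acid (3R,4R,5S)-5-hydroxy-3-(6-methylheptanoyloxy)-4-tigloyloxycyclohex-1-ene-1-carboxylic acid F6.
- Lewis-acid-catalysed acetylation with 10 and catalytic Sc(OTf)3 in MeCN at 0 °C acetylates O5. It also turns the acid transiently into the mixed acetic anhydride of the target F7.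
- F7 is hydrolysed to 12 during the aqueous THF work-up.

## Further compounds
F1 | step 3 | 4-methoxybenzyl 3,4-O-isopropylideneshikimate (3α,4α-acetonide, 5β-OH) | CC1(C)O[C@H]2[C@H](O)CC(C(=O)OCc3ccc(OC)cc3)=C[C@H]2O1
F2 | step 3 | 4-methoxybenzyl 5-O-acetyl-3,4-O-isopropylidene-5-epi-shikimate (5α-OAc) | CC1(C)O[C@H]2[C@@H](OC(C)=O)CC(C(=O)OCc3ccc(OC)cc3)=C[C@H]2O1
F3 | step 3 | 4-methoxybenzyl 5-O-acetyl-5-epi-shikimate (3α-OH, 4α-OH, 5α-OAc) | O[C@H]1[C@@H](OC(C)=O)CC(C(=O)OCc2ccc(OC)cc2)=C[C@H]1O
F4 | step 3 | 4-methoxybenzyl 5-O-acetyl-3-O-(6-methylheptanoyl)-5-epi-shikimate (4α-OH free) | O[C@H]1[C@@H](OC(C)=O)CC(C(=O)OCc2ccc(OC)cc2)=C[C@H]1OC(=O)CCCCC(C)C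
F5 | step 2 | 4-methoxybenzyl (3α)-3-O-mesyl-4α,5α-epoxide (mesylate of 5) | O1[C@H]2[C@@H]1CC(C(=O)OCc3ccc(OC)cc3)=C[C@H]2OS(C)(=O)=O
F6 | step 4 | (3R,4R,5S)-5-hydroxy-3-(6-methylheptanoyloxy)-4-tigloyloxycyclohex-1-ene-1-carboxylic acid | C/C=C(\C)C(=O)O[C@@H]1[C@@H](O)CC(C(=O)O)=C[C@H]1OC(=O)CCCCC(C)C
F7 | step 4 | mixed acetic anhydride of the target acid | C/C=C(\C)C(=O)O[C@@H]1[C@@H](OC(C)=O)CC(C(=O)OC(C)=O)=C[C@H]1OC(=O)CCCCC(C)C
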